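**Plan**
1. Numbering (eremophilane): ring A = C1, C2, C3 (ester O), C4 (CH3), C5 (CH3), C10 (OH); ring B = C5, C6 (=CH), C7, C8 (C=O), C9, C10; side chain C11 (H, CH3) and C12 (CO2H) on C7.
2. Cuts: first the C3–O ester bond and the C12 oxidation level, then C6=C7 (opens ring B), then C5–C6 together with C9–C10 (a (2+2) pair), last C4–CH3 and the C8–alkyne bond.
3. Enabling feature: C6 sits on the quaternary C5 and is 1,5-related to the C8 ketone through C5–C10–C9, so ring B is the condensation product of a non-enolisable C6 aldehyde (or iminium) with C7; a cyclobutane C5–C6–C9–C10 releases exactly this 1,5-pair when C6–C9 is cleaved.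
4. Forward: ring A enone → asymmetric methyl addition trapped as the C5=C10 enol silane; acid-catalysed (2+2) with an ynone carrying C6–C9 and C11–C13 gives a ring-A-fused cyclobutene (temporary ring); an amine-triggered aza-Michael/retro-Mannich/Mannich/elimination cascade moves C6 from C9 to C7 and closes ring B; then C3 ketone → axial alcohol → angelate, desilylation, C12 alcohol → acid.
5. Stereochemistry: C4 from the copper–phosphoramidite catalyst; C5 and C10 together from the (2+2) (anti to the C4 methyl, cis fusion); C3 from equatorial hydride delivery anti to the axial C5 methyl; C11 from (R)-β-methyl-γ-butyrolactone; the Z alkene from angelic acid.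

Key step: step 8

Remark: (R)-4-methyldihydrofuran-2(3H)-one is assumed to be purchasable as a chiral-pool building block.

**Step 1**
Reactants: 1 1,4-dioxaspiro[4.5]dec-6-en-8-one
Product: 2 7-iodo-1,4-dioxaspiro[4.5]dec-6-en-8-one
Conditions: I2, pyridine, CH2Cl2, 0 °C → rt
Reagents that add atoms: iodine, II
Why: Johnson α-iodination of an enone (pyridine conjugate addition, iodination of the enolate, elimination) places iodine only on the α-carbon, and the basic medium leaves the dioxolane intact.

**Step 2**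
Reactants: 2 7-iodo-1,4-dioxaspiro[4.5]dec-6-en-8-one
Product: 3 7-methyl-1,4-dioxaspiro[4.5]dec-6-en-8-one
Conditions: trimethylboroxine, Pd(PPh3)4 (5 mol%), Cs2CO3, 1,4-dioxane/H2O, 90 °C
Reagents that add atoms: trimethylboroxine, CB1OB(C)OB(C)O1
Why: Suzuki–Miyaura methylation of the 2-iodoenone (oxidative addition of zerovalent palladium into the C–I bond, transmetalation, reductive elimination) should give the 2-methylenone without touching the ketal.

**Step 3**
Reactants: 3 7-methyl-1,4-dioxaspiro[4.5]dec-6-en-8-one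
Product: 5 tert-butyl{[(6R)-6,7-dimethyl-1,4-dioxaspiro[4.5]dec-7-en-8-yl]oxy}dimethylsilane, via aluminium enolate 4 (not isolated)
Conditions: AlMe3, Cu(O2CC4H3S) (copper thiophene-2-carboxylate, 3 mol%), BINOL-derived N,N-bis(1-phenylethyl)phosphoramidite (6 mol%, antipode matched to the 6R product in a pilot run), Et2O, −30 °C; then TBSOTf, −30 → 0 °C
Reagents that add atoms: trimethylaluminium, C[Al](C)C (methyl in 5, aluminium only in 4); tert-butyldimethylsilyl triflate, CC(C)(C)[Si](C)(C)OS(=O)(=O)C(F)(F)F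
Why: Copper-catalysed asymmetric conjugate addition of AlMe3 to an α-substituted cyclohexenone should set the methyl-bearing centre (C6 of the spiro numbering, C4 of the target) under control of the chiral phosphoramidite, and O-silylation of the aluminium enolate fixes the tetrasubstituted enol ether regiospecifically.

**Step 4**
Reactants: 6 (R)-4-methyldihydrofuran-2(3H)-one
Product: 7 (R)-4-hydroxy-N-methoxy-N,3-dimethylbutanamide
Conditions: MeNH(OMe)·HCl, i-PrMgCl, THF, −20 → 0 °C
Reagents that add atoms: N,O-dimethylhydroxylamine hydrochloride, CNOC.Cl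
Why: Weinreb aminolysis of the lactone by the chloromagnesium amide formed in the flask should open the ring without touching the stereocentre, which is β to the carbonyl and comes from the chiral pool.

**Step 5**
Reactants: 7 (R)-4-hydroxy-N-methoxy-N,3-dimethylbutanamide
Product: 8 (R)-4-[(tert-butyldiphenylsilyl)oxy]-N-methoxy-N,3-dimethylbutanamide
Conditions: TBDPSCl, imidazole, DMF, rt
Reagents that add atoms: tert-butyldiphenylsilyl chloride, CC(C)(C)[Si](Cl)(c1ccccc1)c1ccccc1
Why: Imidazole-promoted silylation of the primary alcohol blocks relactonisation and gives an ether that should survive every later acidic and basic step.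

**Step 6**
Reactants: 8 (R)-4-[(tert-butyldiphenylsilyl)oxy]-N-methoxy-N,3-dimethylbutanamide
Product: 9 (R)-6-[(tert-butyldiphenylsilyl)oxy]-5-methylhex-1-yn-3-one
Conditions: HC≡CMgBr, THF, 0 °C; cold aq. NaHSO4 quench
Reagents that add atoms: ethynylmagnesium bromide, C#C[Mg]Br
Why: Weinreb ketone synthesis, in which the magnesium chelate stops the addition at the ketone stage and the cold acidic quench prevents conjugate addition of the released amine to the ynone.

**Step 7**
Reactants: 5 tert-butyl{[(6R)-6,7-dimethyl-1,4-dioxaspiro[4.5]dec-7-en-8-yl]oxy}dimethylsilane; 9 (R)-6-[(tert-butyldiphenylsilyl)oxy]-5-methylhex-1-yn-3-one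
Product: 10 (3R)-1-[(1R,2R,6R)-6-{[tert-butyl(dimethyl)silyl]oxy}-1,2-dimethylspiro[bicyclo[4.2.0]oct-7-ene-3,2'-[1,3]dioxolan]-7-yl]-4-{[tert-butyl(diphenyl)silyl]oxy}-3-methylbutan-1-one (cis-fused cyclobutene C5–C6=C9–C10)
Conditions: Tf2NH (3 mol%), CH2Cl2, −78 → −40 °C; Et3N quench
Reagents that add atoms: none
Why: Acid-catalysed (2+2) cycloaddition of a silyl enol ether with an acetylenic ketone (Mukaiyama–Michael addition, then closure of the allenyl silyl ether onto the silyloxocarbenium ion) in which C5 should attack the ynone terminus anti to the pseudoaxial C4 methyl and closure at C10 must follow on the same face, so the quaternary C5 and the siloxy-bearing C10 are set together with methyl and OTBS cis.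

**Step 8**
Reactants: 10 cis-fused cyclobutenyl ketone (as named in step 7)
Product: 14 (11R)-10β-(tert-butyldimethylsilyloxy)-12-(tert-butyldiphenylsilyloxy)-3,3-(ethylenedioxy)eremophil-6-en-8-one, via aminocyclobutane 11 (not isolated), via seco-iminium 12 (not isolated), via Mannich base 13 (not isolated)
Conditions: pyrrolidine (1.2 equiv), AcOH (1.2 equiv), MeCN, 23 → 50 °C
Reagents that add atoms: pyrrolidine, C1CCNC1, and acetic acid, CC(=O)O (both only in the intermediates 11–13; neither leaves atoms in 14)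
Why: Proposed new method: pyrrolidine adds to C6 of the strained cyclobutenyl ketone (aza-Michael) to give the 2-aminocyclobutyl ketone 11, whose nitrogen lone pair expels the C9 enolate by cleaving C6–C9 (retro-Mannich, driven by about 26 kcal/mol of ring strain) to the iminium 12; the C8 ketone then enolises towards C7 and closes ring B by Mannich attack on the iminium carbon C6 (13), and E1cB loss of pyrrolidine leaves the C6=C7 enone, so the amine turns over and the step is a net isomerisation of 10. The closest known reaction types are the retro-Mannich/Mannich cascade of 2-aminocyclobutyl ketones made by vinylogous amide photocycloaddition, the de Mayo retro-aldol fragmentation, and the amine-mediated aldol condensation of 1,5-ketoaldehydes. The only ring closed is ring B, in a 6-(enolendo)-exo-trig mode at C6. No new stereocentre remains (C6 and C7 end sp2); C5 and C10 keep the configuration set in step 7 because the bonds C5–C6 and C9–C10 are never broken, and C11 is not acidic at the CH2OSi oxidation level. The selectivities needed are cleavage of C6–C9 rather than C9–C10, secured by the nitrogen push at C6 and by keeping O10 silylated so that no alkoxide can start a retro-aldol, and attack by C7 rather than C9, secured because C9 attack only re-forms the strained cyclobutane reversibly while the quaternary C5 leaves the iminium no way to enolise.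

**Step 9**
Reactants: 14 (11R)-10β-(tert-butyldimethylsilyloxy)-12-(tert-butyldiphenylsilyloxy)-3,3-(ethylenedioxy)eremophil-6-en-8-one
Product: 15 (11R)-10β-(tert-butyldimethylsilyloxy)-12-(tert-butyldiphenylsilyloxy)eremophil-6-ene-3,8-dione
Conditions: PPTS, acetone/H2O (10:1), 50 °C
Reagents that add atoms: water, O
Why: Acid-catalysed hydrolysis of the dioxolane under conditions mild enough for the tertiary TBS ether, the TBDPS ether and the β-siloxy ketone, with C4 (now α to a ketone) keeping its equatorial methyl, the more stable arrangement.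

**Step 10**
Reactants: 15 (11R)-10β-(tert-butyldimethylsilyloxy)-12-(tert-butyldiphenylsilyloxy)eremophil-6-ene-3,8-dione
Product: 16 (11R)-10β-(tert-butyldimethylsilyloxy)-12-(tert-butyldiphenylsilyloxy)-3β-hydroxyeremophil-6-en-8-one
Conditions: LiBH(sec-Bu)3 (1.1 equiv), THF, −78 °C; aq. NH4Cl
Reagents that add atoms: none
Why: Bulky-hydride reduction under steric approach control, in which the saturated C3 ketone should react ahead of the hindered α-branched enone and hydride should enter on the equatorial trajectory from the α face because the β face is blocked by the syn-axial C5 methyl, giving the axial 3β-alcohol cis to the C4 methyl.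

**Step 11**
Reactants: 16 (11R)-10β-(tert-butyldimethylsilyloxy)-12-(tert-butyldiphenylsilyloxy)-3β-hydroxyeremophil-6-en-8-one; 17 angelic acid [(Z)-2-methylbut-2-enoic acid]
Product: 19 (11R)-3β-angeloyloxy-10β-(tert-butyldimethylsilyloxy)-12-(tert-butyldiphenylsilyloxy)eremophil-6-en-8-one, via mixed anhydride 18 (not isolated)
Conditions: 17, 2,4,6-trichlorobenzoyl chloride, Et3N, toluene, rt; then 16, 80 °C
Reagents that add atoms: 2,4,6-trichlorobenzoyl chloride, O=C(Cl)c1c(Cl)cc(Cl)cc1Cl (only in intermediate 18)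
Why: Yamaguchi-type esterification through the angelic 2,4,6-trichlorobenzoic mixed anhydride, run without DMAP so that the Z alkene should not isomerise to the tiglate, acylates the only free hydroxyl with retention at C3.

**Step 12**
Reactants: 19 (11R)-3β-angeloyloxy-10β-(tert-butyldimethylsilyloxy)-12-(tert-butyldiphenylsilyloxy)eremophil-6-en-8-one
Product: 20 (11R)-3β-angeloyloxy-10β,12-dihydroxyeremophil-6-en-8-one
Conditions: HF·pyridine, pyridine/THF, 0 °C → rt
Reagents that add atoms: none
Why: Fluoride-mediated Si–O cleavage with buffered HF·pyridine should remove both the tertiary TBS and the primary TBDPS ether under non-basic conditions that spare the β-hydroxy ketone, the angelate and C11.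

**Step 13**
Reactants: 20 (11R)-3β-angeloyloxy-10β,12-dihydroxyeremophil-6-en-8-one
Product: 22 (2R)-2-[(4aS,7S,8R,8aR)-4a-hydroxy-8,8a-dimethyl-7-{[(2Z)-2-methylbut-2-enoyl]oxy}-3-oxo-3,4,4a,5,6,7,8,8a-octahydronaphthalen-2-yl]propanoic acid, via aldehyde 21 (not isolated)
Conditions: TEMPO (0.2 equiv), PhI(OAc)2 (2.2 equiv), MeCN/H2O (1:1), 0 °C → rt
Reagents that add atoms: water, O
Why: Oxoammonium (TEMPO/PhI(OAc)2) oxidation in aqueous acetonitrile takes only the primary alcohol through aldehyde and hydrate to the acid, the tertiary alcohol being inert, and the near-neutral medium should keep the α-stereocentre C11 intact.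

**Compound list**
1 | 1,4-dioxaspiro[4.5]dec-6-en-8-one | O=C1C=CC2(CC1)OCCO2 | starting material
2 | 7-iodo-1,4-dioxaspiro[4.5]dec-6-en-8-one | O=C1C(I)=CC2(CC1)OCCO2 | intermediate
3 | 7-methyl-1,4-dioxaspiro[4.5]dec-6-en-8-one | O=C1C(C)=CC2(CC1)OCCO2 | intermediate
4 | dimethylaluminium (6R)-6,7-dimethyl-1,4-dioxaspiro[4.5]dec-7-en-8-olate | C[C@@H]1C(C)=C(O[Al](C)C)CCC12OCCO2 | intermediate
5 | tert-butyl{[(6R)-6,7-dimethyl-1,4-dioxaspiro[4.5]dec-7-en-8-yl]oxy}dimethylsilane | C[C@@H]1C(C)=C(O[Si](C)(C)C(C)(C)C)CCC12OCCO2 | intermediate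
6 | (R)-4-methyldihydrofuran-2(3H)-one | O=C1C[C@@H](C)CO1 | starting material
7 | (R)-4-hydroxy-N-methoxy-N,3-dimethylbutanamide | CON(C)C(=O)C[C@@H](C)CO | intermediate
8 | (R)-4-[(tert-butyldiphenylsilyl)oxy]-N-methoxy-N,3-dimethylbutanamide | CON(C)C(=O)C[C@@H](C)CO[Si](c1ccccc1)(c1ccccc1)C(C)(C)C | intermediate
9 | (R)-6-[(tert-butyldiphenylsilyl)oxy]-5-methylhex-1-yn-3-one | C#CC(=O)C[C@@H](C)CO[Si](c1ccccc1)(c1ccccc1)C(C)(C)C | intermediate
10 | (3R)-1-[(1R,2R,6R)-6-{[tert-butyl(dimethyl)silyl]oxy}-1,2-dimethylspiro[bicyclo[4.2.0]oct-7-ene-3,2'-[1,3]dioxolan]-7-yl]-4-{[tert-butyl(diphenyl)silyl]oxy}-3-methylbutan-1-one | C[C@@H]1[C@@]2(C)C=C(C(=O)C[C@@H](C)CO[Si](c3ccccc3)(c3ccccc3)C(C)(C)C)[C@@]2(O[Si](C)(C)C(C)(C)C)CCC14OCCO4 | intermediate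
11 | aza-Michael adduct: 10 with pyrrolidin-1-yl on C6 and H on C9 (2-aminocyclobutyl ketone, C6 and C9 undefined) | C[C@@H]1[C@@]2(C)C(N3CCCC3)C(C(=O)C[C@@H](C)CO[Si](c3ccccc3)(c3ccccc3)C(C)(C)C)[C@@]2(O[Si](C)(C)C(C)(C)C)CCC14OCCO4 | intermediate
12 | ring-opened iminium acetate: ring A with (CH3)(CH=N+ pyrrolidinium) on C5 and (OTBS)(CH2C(=O)CH2CH(CH3)CH2OTBDPS) on C10 | C[C@@H]1[C@@](C)(C=[N+]2CCCC2)[C@@](O[Si](C)(C)C(C)(C)C)(CC(=O)C[C@@H](C)CO[Si](c2ccccc2)(c2ccccc2)C(C)(C)C)CCC13OCCO3.CC(=O)[O-] | intermediate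
13 | Mannich base: 14 with pyrrolidin-1-yl on C6 and H on C7 in place of the C6=C7 bond (C6 and C7 undefined) | C[C@@H]1[C@@]2(C)C(N3CCCC3)C([C@@H](C)CO[Si](c3ccccc3)(c3ccccc3)C(C)(C)C)C(=O)C[C@@]2(O[Si](C)(C)C(C)(C)C)CCC14OCCO4 | intermediate
14 | (11R)-10β-(tert-butyldimethylsilyloxy)-12-(tert-butyldiphenylsilyloxy)-3,3-(ethylenedioxy)eremophil-6-en-8-one (cis-fused) | O1CCOC12CC[C@]3(O[Si](C)(C)C(C)(C)C)CC(=O)C([C@@H](C)CO[Si](c4ccccc4)(c4ccccc4)C(C)(C)C)=C[C@]3(C)[C@H]2C | intermediate
15 | (11R)-10β-(tert-butyldimethylsilyloxy)-12-(tert-butyldiphenylsilyloxy)eremophil-6-ene-3,8-dione | O=C1CC[C@]2(O[Si](C)(C)C(C)(C)C)CC(=O)C([C@@H](C)CO[Si](c3ccccc3)(c3ccccc3)C(C)(C)C)=C[C@]2(C)[C@H]1C | intermediate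
16 | (11R)-10β-(tert-butyldimethylsilyloxy)-12-(tert-butyldiphenylsilyloxy)-3β-hydroxyeremophil-6-en-8-one | O[C@H]1CC[C@]2(O[Si](C)(C)C(C)(C)C)CC(=O)C([C@@H](C)CO[Si](c3ccccc3)(c3ccccc3)C(C)(C)C)=C[C@]2(C)[C@H]1C | intermediate
17 | angelic acid, (Z)-2-methylbut-2-enoic acid | C/C=C(/C)C(=O)O | starting material
18 | (Z)-2-methylbut-2-enoic 2,4,6-trichlorobenzoic anhydride | C/C=C(/C)C(=O)OC(=O)c1c(Cl)cc(Cl)cc1Cl | intermediate
19 | (11R)-3β-angeloyloxy-10β-(tert-butyldimethylsilyloxy)-12-(tert-butyldiphenylsilyloxy)eremophil-6-en-8-one | C/C=C(/C)C(=O)O[C@H]1CC[C@]2(O[Si](C)(C)C(C)(C)C)CC(=O)C([C@@H](C)CO[Si](c3ccccc3)(c3ccccc3)C(C)(C)C)=C[C@]2(C)[C@H]1C | intermediate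
20 | (11R)-3β-angeloyloxy-10β,12-dihydroxyeremophil-6-en-8-one | C/C=C(/C)C(=O)O[C@H]1CC[C@]2(O)CC(=O)C([C@@H](C)CO)=C[C@]2(C)[C@H]1C | intermediate
21 | (11R)-3β-angeloyloxy-10β-hydroxy-8-oxoeremophil-6-en-12-al | C/C=C(/C)C(=O)O[C@H]1CC[C@]2(O)CC(=O)C([C@@H](C)C=O)=C[C@]2(C)[C@H]1C | intermediate
22 | (2R)-2-[(4aS,7S,8R,8aR)-4a-hydroxy-8,8a-dimethyl-7-{[(2Z)-2-methylbut-2-enoyl]oxy}-3-oxo-3,4,4a,5,6,7,8,8a-octahydronaphthalen-2-yl]propanoic acid | C/C=C(/C)C(=O)O[C@H]1CC[C@]2(O)CC(=O)C([C@@H](C)C(=O)O)=C[C@]2(C)[C@H]1C | target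

**Count**
Total steps: 13. Longest linear sequence: 10 steps (steps 1, 2, 3, 7, 8, 9, 10, 11, 12, 13; the branch from 6 through steps 4, 5, 6 is equally long).

**Steps most likely to fail**

Step 8 (Proposed new method). Conjugate addition of the amine at the neopentyl cyclobutene carbon C6 may be too slow, or loss of silanol from C10 after ring opening may outrun the Mannich closure. The fallback sets out from 10 and comes back at 14, using known reactions one at a time. Copper-catalysed conjugate borylation (CuCl, NaOt-Bu, a bisphosphine, B2pin2, MeOH, THF) should give the β-boryl cyclobutyl ketone F1. Oxidation with NaBO3·4H2O should give the 2-acylcyclobutanol F2, which should undergo de Mayo-type retro-aldol cleavage of C6–C9 in the mildly basic medium to the 1,5-keto aldehyde F3. Piperidinium acetate in warm benzene should then close ring B by intramolecular aldol condensation of C7 onto C6 to give 14.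

Step 7. The silyl triflimide may ionise the dioxolane, or the zwitterion may collapse by silyl transfer to the open Michael adduct instead of closing the four-membered ring.

Step 3. The doubly hindered enone (α-methyl, γ,γ-dialkoxy) may react slowly, with low enantioselectivity, or by competing 1,2-addition. The fallback sets out from 1 and comes back at 5, introducing the C5 methyl as an electrophile instead. Copper–phosphoramidite-catalysed addition of Me2Zn (Cu(OTf)2, toluene, −30 °C) to the unsubstituted enone 1, with TMSOTf trapping, should give the regiodefined enol silane F4. MeLi followed by MeI should give the 6,7-dimethyl ketone F5 as C7 epimers, which is of no consequence. Equilibrating silylation (TBSCl, NaI, Et3N, MeCN, 70 °C) should then give the tetrasubstituted enol silane 5.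

**Further compounds**
F1 | step 8 | β-boryl cyclobutyl ketone: 10 with pinacolboryl on C6 and H on C9 | C[C@@H]1[C@@]2(C)C(B3OC(C)(C)C(C)(C)O3)C(C(=O)C[C@@H](C)CO[Si](c3ccccc3)(c3ccccc3)C(C)(C)C)[C@@]2(O[Si](C)(C)C(C)(C)C)CCC14OCCO4
F2 | step 8 | 2-acylcyclobutanol: 10 with OH on C6 and H on C9 | C[C@@H]1[C@@]2(C)C(O)C(C(=O)C[C@@H](C)CO[Si](c3ccccc3)(c3ccccc3)C(C)(C)C)[C@@]2(O[Si](C)(C)C(C)(C)C)CCC14OCCO4
F3 | step 8 | 1,5-keto aldehyde: ketal-protected ring A with (CH3)(CHO) on C5 and (OTBS)(CH2C(=O)CH2CH(CH3)CH2OTBDPS) on C10 | C[C@@H]1[C@@](C)(C=O)[C@@](O[Si](C)(C)C(C)(C)C)(CC(=O)C[C@@H](C)CO[Si](c2ccccc2)(c2ccccc2)C(C)(C)C)CCC13OCCO3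
F4 | step 3 | trimethyl{[(6R)-6-methyl-1,4-dioxaspiro[4.5]dec-7-en-8-yl]oxy}silane | C[C@@H]1C=C(O[Si](C)(C)C)CCC12OCCO2
F5 | step 3 | (6R)-6,7-dimethyl-1,4-dioxaspiro[4.5]decan-8-one (C7 epimers) | C[C@@H]1C(C)C(=O)CCC12OCCO2
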